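**Plan**

1. Numbering used throughout: decalin C1–C10 (C10 and C4 are the quaternary CH3-bearing carbons of ring A, C5 the ring-fusion CH between them, ring B = C5–C6–C7–C8=C9–C10, C11 the benzylic CH2); right half: Ca (carbinol), Cb (CH–CH3), Ce (CH–O), Cf (quaternary).
2. Retrosynthetic cuts, in order: the two ArO–SO3H bonds; the Ca–CH2 bond of the two-carbon link (alkyllithium + oxepane ketone); C5–C6 of ring B (radical ring closure); C9–C11 (Negishi) and C8–C9 (Dieckmann) inside a temporary δ-lactone.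
3. Forward: ring A (from ethyl 2-oxocyclohexanecarboxylate) receives C10 and C4; the C10 ester carbon becomes C9 of a lactone whose ring oxygen ties C5 to C7 and locks C8=C9 as Z; the lactone is opened to a C5 carbinol plus a C9=C8–C7=C6 diene and ring B is closed; the oxepane is closed on a yeast-derived hydroxy ketone before the halves are joined; sulfation is last.
4. Enabling feature: C5 is a secondary carbon of ring A held between the quaternary C4 and C10. Its xanthate has no β-hydrogen and its radical can only reach C6, the terminus of the (Z)-dienyl group on C10; the axial C10 methyl and C4 chain shield one face, which gives the cis ring fusion.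
5. Stereochemistry: C10 from a valine-enamine methylation, C4 from ligand-controlled Pd decarboxylative allylation, C5 from the key cyclisation, Ce/Cf from yeast desymmetrisation, Cb by equilibration, Ca by equatorial addition trans to the Cb methyl.

Key step: step 15

Assumptions: the target is taken as the free bis(hydrogen sulfate) drawn, obtained from its pyridinium salt on an H+ resin; in step 2 the L-valine auxiliary in toluene/HMPA is taken to give the (R)-ester (otherwise the D-auxiliary is used); the C5 carbinol configuration drawn for 10–21 is the expected one and is erased in step 15, so its epimer would serve equally.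

**Route**

Step 1
Reactants: 1 ethyl 2-oxocyclohexane-1-carboxylate; 2 tert-butyl L-valinate
Product: 3 ethyl 2-{[(2S)-1-tert-butoxy-3-methyl-1-oxobutan-2-yl]amino}cyclohex-1-ene-1-carboxylate
Conditions: BF3·OEt2 (cat.), PhH, reflux, Dean–Stark
Reagents that add atoms: none
Why: Condensation of the β-keto ester with the amino ester gives the hydrogen-bonded enamino ester that carries the chiral auxiliary for the next step.

Step 2
Reactants: 3 valine enamine
Product: 5 ethyl (1R)-1-methyl-2-oxocyclohexane-1-carboxylate, via methylated ketimine 4 (not isolated)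
Conditions: LDA, toluene, −78 °C; HMPA (1 equiv); MeI, −78 °C; then 1 M HCl, 0 °C
Reagents that add atoms: iodomethane CI; water O
Why: Asymmetric alkylation of a chelated chiral lithioenamine, in which the valine ester side chain and the lithium coordination sphere block one face so that MeI sets the quaternary centre C10, followed by imine hydrolysis that returns the auxiliary.

Step 3
Reactants: 5 (R)-keto ester
Product: 6 ethyl (1R)-1,3-dimethyl-2-oxocyclohexane-1-carboxylate (both C3 epimers)
Conditions: LDA, THF, −78 °C; MeI, −78 → 0 °C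
Reagents that add atoms: iodomethane CI
Why: Enolate alkylation is regiospecific because only C3 (the future C4) carries α-hydrogens, and the new CH centre is made planar again in step 4.

Step 4
Reactants: 6 dimethyl keto ester
Product: 7 ethyl (1R)-1,3-dimethyl-2-{[(prop-2-en-1-yloxy)carbonyl]oxy}cyclohex-2-ene-1-carboxylate
Conditions: KHMDS, THF, −78 °C; allyl chloroformate, −78 → 0 °C
Reagents that add atoms: allyl chloroformate C=CCOC(=O)Cl
Why: O-Acylation of the only possible (tetrasubstituted) potassium enolate by the hard chloroformate gives the allyl enol carbonate needed for decarboxylative allylation.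

Step 5
Reactants: 7 allyl enol carbonate
Product: 8 ethyl (1R,3S)-1,3-dimethyl-2-oxo-3-(prop-2-en-1-yl)cyclohexane-1-carboxylate
Conditions: Pd2(dba)3 (2.5 mol %), (S)-t-Bu-PHOX (6 mol %), THF, 25 °C
Reagents that add atoms: none
Why: Decarboxylative asymmetric Tsuji allylation, in which loss of CO2 gives a Pd π-allyl/enolate pair and the PHOX ligand directs allylation to one face of the enolate, sets the quaternary centre C4 with its methyl trans to the C10 methyl.

Step 6
Reactants: 8 allyl keto ester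
Product: 10 ethyl (1R,2S,3S)-2-hydroxy-3-(2-hydroxyethyl)-1,3-dimethylcyclohexane-1-carboxylate, via keto aldehyde 9 (not isolated)
Conditions: O3, CH2Cl2/MeOH, −78 °C; then NaBH4 (excess), −78 → 23 °C
Reagents that add atoms: ozone [O-][O+]=O
Why: Ozonolysis with borohydride work-up shortens the allyl group to the two-carbon alcohol and reduces the ester-activated C5 ketone, with hydride expected anti to the axial ester/methyl pair (carbinol cis to the ester).

Step 7
Reactants: 10 diol
Product: 11 ethyl (1R,2S,3S)-3-[2-(tert-butyldimethylsilyloxy)ethyl]-2-hydroxy-1,3-dimethylcyclohexane-1-carboxylate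
Conditions: TBSCl, imidazole, DMF, 0 °C
Reagents that add atoms: tert-butyldimethylsilyl chloride C[Si](C)(Cl)C(C)(C)C
Why: Silylation is selective for the primary alcohol because the C5 hydroxyl lies between two quaternary carbons.

Step 8
Reactants: 11 silyl ether
Product: 12 ethyl (1R,2S,3S)-3-[2-(tert-butyldimethylsilyloxy)ethyl]-1,3-dimethyl-2-(propanoyloxy)cyclohexane-1-carboxylate
Conditions: EtCOCl, pyridine, DMAP, CH2Cl2, 0 → 40 °C
Reagents that add atoms: propanoyl chloride CCC(=O)Cl
Why: DMAP-catalysed acylation under forcing conditions esterifies the hindered C5 hydroxyl and brings in C7, C8 and the C8 methyl.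

Step 9
Reactants: 12 propanoate
Product: 13 (4aR,8S,8aS)-8-[2-(tert-butyldimethylsilyloxy)ethyl]-4-hydroxy-3,4a,8-trimethyl-4a,5,6,7,8,8a-hexahydro-2H-chromen-2-one (enol form of the cis-fused β-keto lactone)
Conditions: LiHMDS (3 equiv), THF, −78 → 0 °C; aq. NH4Cl
Reagents that add atoms: none
Why: Dieckmann (intramolecular Claisen) condensation of the propanoate enolate onto the neighbouring cis ethyl ester through a six-membered transition state, driven by deprotonation of the product, joins C8 to C9 inside a ring that holds C7 and C10 cis.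

Step 10
Reactants: 13 enol lactone
Product: 14 (4aR,8S,8aS)-8-[2-(tert-butyldimethylsilyloxy)ethyl]-3,4a,8-trimethyl-2-oxo-4a,5,6,7,8,8a-hexahydro-2H-chromen-4-yl trifluoromethanesulfonate
Conditions: Tf2O, Et3N, CH2Cl2, −78 °C
Reagents that add atoms: trifluoromethanesulfonic anhydride O=S(=O)(OS(=O)(=O)C(F)(F)F)C(F)(F)F
Why: O-Sulfonylation of the vinylogous acid gives a cyclic enol triflate whose alkene geometry is fixed by the ring.

Step 11
Reactants: 14 enol triflate; 15 2-(chloromethyl)-1,4-dimethoxybenzene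
Product: 17 (4aS,8S,8aS)-8-[2-(tert-butyldimethylsilyloxy)ethyl]-4-(2,5-dimethoxybenzyl)-3,4a,8-trimethyl-4a,5,6,7,8,8a-hexahydro-2H-chromen-2-one, via (2,5-dimethoxybenzyl)zinc chloride 16 (not isolated)
Conditions: 15, Zn dust, LiCl, THF, 25 °C; then 14, Pd(PPh3)4 (5 mol %), THF, 50 °C
Reagents that add atoms: none
Why: Negishi coupling (oxidative addition into the electron-poor enol triflate, transmetallation from the benzylzinc reagent, reductive elimination) puts C11 and the arene on C9 with the ring-locked alkene geometry retained.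

Step 12
Reactants: 17 benzyl lactone
Product: 18 (4aS,8S,8aS)-8-[2-(tert-butyldimethylsilyloxy)ethyl]-4-(2,5-dimethoxybenzyl)-3,4a,8-trimethyl-4a,5,6,7,8,8a-hexahydro-2H-chromen-2-ol (both C2 epimers)
Conditions: DIBAL-H (1.2 equiv), CH2Cl2, −78 °C; Rochelle salt
Reagents that add atoms: none
Why: 1,2-Reduction of the unsaturated lactone by DIBAL-H at low temperature stops at the aluminium hemiacetal, which gives the lactol on work-up.

Step 13
Reactants: 18 lactol
Product: 20 (1S,2S,6S)-6-[2-(tert-butyldimethylsilyloxy)ethyl]-2-[(2Z)-1-(2,5-dimethoxyphenyl)-3-methylpenta-2,4-dien-2-yl]-2,6-dimethylcyclohexan-1-ol, via hydroxy enal 19 (not isolated)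
Conditions: Ph3PCH3Br, KHMDS, THF, 0 °C; then 18, −78 → 0 °C
Reagents that add atoms: methyltriphenylphosphonium bromide C[P+](c1ccccc1)(c1ccccc1)c1ccccc1.[Br-]
Why: Wittig methylenation of the open hydroxy enal tautomer adds C6 and frees the C5 hydroxyl, while the Z geometry of C8=C9 set in the ring is kept.

Step 14
Reactants: 20 hydroxy diene
Product: 21 O-{(1S,2S,6S)-6-[2-(tert-butyldimethylsilyloxy)ethyl]-2-[(2Z)-1-(2,5-dimethoxyphenyl)-3-methylpenta-2,4-dien-2-yl]-2,6-dimethylcyclohexyl} S-methyl carbonodithioate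
Conditions: KH, THF, 0 °C; CS2; MeI, 23 °C
Reagents that add atoms: carbon disulfide S=C=S; iodomethane CI
Why: Xanthate formation (alkoxide addition to CS2, then S-methylation) converts the C5 carbinol into a radical precursor that cannot undergo Chugaev elimination, since neither neighbour of C5 bears hydrogen.

Step 15
Reactants: 21 xanthate
Product: 22 cis-fused (4S,5S,10R)-4-[2-(tert-butyldimethylsilyloxy)ethyl]-9-(2,5-dimethoxybenzyl)-4,8,10-trimethyl-Δ8(9)-octalin (5-H cis to 10-CH3)
Conditions: Bu3SnH (1.3 equiv, syringe pump, 6 h), AIBN (0.2 equiv), PhH (0.005 M), 80 °C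
Reagents that add atoms: none
Why: Bu3Sn• adds to the thiocarbonyl and the adduct fragments at the C5–O bond (Barton–McCombie) to give the secondary C5 radical, which adds to the diene terminus C6 and leaves an allyl radical over C7–C8–C9 that takes hydrogen from Bu3SnH at the less hindered C7, so the tetrasubstituted C8=C9 alkene is regenerated; the closest known reaction type is the tin-hydride cyclisation of a xanthate-derived alkyl radical onto a 1,3-diene. Ring B closes in the 6-endo-trig mode, because the 5-exo alternative (attack at C7) would give an unstabilised primary radical through a cyclopentene-forming transition state containing the C8=C9 double bond. The new stereocentre C5 is controlled by ring A: in the chair with the dienyl group equatorial, the C10 methyl and the C4 side chain are both axial on one face of the radical, so C6 bonds axially from the open face, which puts C5–C6 cis to C10–C9 and the C5 hydrogen cis to the C10 methyl. The step needs cyclisation to outrun direct reduction of the C5 radical, which is served by slow stannane addition at high dilution and by the absence of any 1,5-transferable hydrogen (the C8 methyl is held trans to C10). It also needs the Z geometry of C8=C9 so that C6 can reach C5, and this was fixed while C7 and C5 were tied together through the lactone oxygen. Because C4 and C10 are quaternary, the radical has no β-hydrogen to lose.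

Step 16
Reactants: 22 cyclised silyl ether
Product: 23 2-[(4S,5S,10R)-9-(2,5-dimethoxybenzyl)-4,8,10-trimethyl-Δ8(9)-octalin-4-yl]ethan-1-ol
Conditions: TBAF, THF, 23 °C
Reagents that add atoms: none
Why: Fluoride cleavage of the primary silyl ether frees the alcohol at the end of the two-carbon link.

Step 17
Reactants: 23 alcohol
Product: 24 (4S,5S,10R)-9-(2,5-dimethoxybenzyl)-4-(2-iodoethyl)-4,8,10-trimethyl-Δ8(9)-octalin
Conditions: I2, PPh3, imidazole, CH2Cl2, 0 → 23 °C
Reagents that add atoms: iodine II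
Why: Appel-type iodination of the unhindered primary alcohol proceeds by SN2 on the alkoxyphosphonium ion.

Step 18
Reactants: 25 2-methylcyclohexane-1,3-dione
Product: 26 2-methyl-2-(prop-2-en-1-yl)cyclohexane-1,3-dione
Conditions: allyl bromide, 1 M NaOH, H2O, 23 °C
Reagents that add atoms: allyl bromide C=CCBr
Why: C-Alkylation of the dione enolate with the allylic bromide gives the prochiral 2,2-disubstituted dione.

Step 19
Reactants: 26 allyl dione
Product: 27 (2S,3S)-3-hydroxy-2-methyl-2-(prop-2-en-1-yl)cyclohexan-1-one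
Conditions: baker's yeast, sucrose, H2O, 30 °C
Reagents that add atoms: none
Why: Enzymatic desymmetrising reduction of one enantiotopic carbonyl from the face anti to the allyl group sets Ce and Cf, with the hydroxyl cis to the allyl group.

Step 20
Reactants: 27 hydroxy ketone; 28 2-methylbut-3-en-2-ol
Product: 29 (2S,3S)-3-hydroxy-2-[(2E)-4-hydroxy-4-methylpent-2-en-1-yl]-2-methylcyclohexan-1-one
Conditions: Hoveyda–Grubbs II (5 mol %), 28 (4 equiv), CH2Cl2, 40 °C
Reagents that add atoms: none
Why: Olefin cross-metathesis of the terminal alkene with the slowly homodimerising tertiary allylic alcohol adds the C(CH3)2OH terminus, and the alkene geometry does not matter.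

Step 21
Reactants: 29 allylic alcohol
Product: 30 (2S,3S)-3-hydroxy-2-(4-hydroxy-4-methylpentyl)-2-methylcyclohexan-1-one
Conditions: H2 (1 atm), Pd/C, EtOAc, 23 °C
Reagents that add atoms: none
Why: Heterogeneous hydrogenation saturates the disubstituted alkene and leaves the ketone and both alcohols untouched.

Step 22
Reactants: 30 keto diol
Product: 31 (5aS,9aS)-2,2,5a-trimethyloctahydro-1-benzoxepin-6(2H)-one
Conditions: TfOH (5 mol %), 4 Å MS, CH2Cl2, 0 °C
Reagents that add atoms: none
Why: Acid-catalysed dehydrative etherification (SN1) traps the tertiary carbocation with the cis secondary hydroxyl in a seven-membered closure, which gives the cis-fused oxepane without touching Ce or Cf.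

Step 23
Reactants: 31 oxepane ketone
Product: 32 (5aS,7R,9aS)-2,2,5a,7-tetramethyloctahydro-1-benzoxepin-6(2H)-one
Conditions: LDA, THF, −78 °C; MeI; then NaOMe, MeOH, 23 °C
Reagents that add atoms: iodomethane CI
Why: Enolate methylation is regiospecific (only Cb has α-hydrogens) and base equilibration should favour the epimer with equatorial methyl in the chair that keeps the ring oxygen axial, that is, methyl cis to the ether oxygen.

Step 24
Reactants: 24 iodide; 32 methyl ketone
Product: 34 (5aS,6R,7R,9aS)-6-{2-[(4S,5S,10R)-9-(2,5-dimethoxybenzyl)-4,8,10-trimethyl-Δ8(9)-octalin-4-yl]ethyl}-2,2,5a,7-tetramethyldecahydro-1-benzoxepin-6-ol, via alkyllithium 33 (not isolated)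
Conditions: 24, t-BuLi (2.1 equiv), Et2O/pentane, −78 °C; then 32 premixed with LaCl3·2LiCl, THF, −78 → 0 °C; aq. NH4Cl
Reagents that add atoms: none
Why: Lithium–iodine exchange followed by 1,2-addition of the primary alkyllithium to the Lewis-acid-activated ketone should occur by equatorial attack, trans to the Cb methyl and away from the axial ring oxygen, which sets Ca with the hydroxyl axial and cis to the Cb methyl.

Step 25
Reactants: 34 coupled dimethyl ether
Product: 35 2-{[(4S,5S,10R)-4-{2-[(5aS,6R,7R,9aS)-6-hydroxy-2,2,5a,7-tetramethyldecahydro-1-benzoxepin-6-yl]ethyl}-4,8,10-trimethyl-Δ8(9)-octalin-9-yl]methyl}cyclohexa-2,5-diene-1,4-dione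
Conditions: CAN (2.5 equiv), MeCN/H2O (2:1), 0 °C
Reagents that add atoms: water O
Why: Oxidative demethylation of the para-dimethoxyarene by cerium(IV) (two one-electron oxidations, water attack, loss of methanol) gives the quinone, and the hindered alkene and tertiary alcohol should survive the short cold exposure.

Step 26
Reactants: 35 quinone
Product: 36 2-{[(4S,5S,10R)-4-{2-[(5aS,6R,7R,9aS)-6-hydroxy-2,2,5a,7-tetramethyldecahydro-1-benzoxepin-6-yl]ethyl}-4,8,10-trimethyl-Δ8(9)-octalin-9-yl]methyl}benzene-1,4-diol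
Conditions: Na2S2O4, THF/H2O, 23 °C, Ar
Reagents that add atoms: none
Why: Dithionite reduction converts the quinone into the hydroquinone, which is used at once.

Step 27
Reactants: 36 hydroquinone
Product: 37 CNP0125037.2, the bis(hydrogen sulfate) of 36
Conditions: SO3·pyridine (10 equiv), pyridine, 40 °C; then Dowex 50W (H+ form), MeOH/H2O, 0 °C
Reagents that add atoms: sulfur trioxide–pyridine complex [O-]S(=O)(=O)[n+]1ccccc1
Why: O-Sulfation of the two phenols with SO3·pyridine should spare the tertiary alcohol, which is flanked by a quaternary carbon and a CH(CH3), and proton exchange of the pyridinium salt gives the free acid.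

**Compound list**

1 | ethyl 2-oxocyclohexane-1-carboxylate | CCOC(=O)C1CCCCC1=O | starting material
2 | tert-butyl L-valinate | CC(C)[C@H](N)C(=O)OC(C)(C)C | starting material
3 | ethyl 2-{[(2S)-1-tert-butoxy-3-methyl-1-oxobutan-2-yl]amino}cyclohex-1-ene-1-carboxylate | CCOC(=O)C1=C(N[C@@H](C(C)C)C(=O)OC(C)(C)C)CCCC1 | intermediate
4 | ethyl (1R)-2-{[(2S)-1-tert-butoxy-3-methyl-1-oxobutan-2-yl]imino}-1-methylcyclohexane-1-carboxylate (not isolated) | CCOC(=O)[C@]1(C)CCCCC1=N[C@@H](C(C)C)C(=O)OC(C)(C)C | intermediate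
5 | ethyl (1R)-1-methyl-2-oxocyclohexane-1-carboxylate | CCOC(=O)[C@]1(C)CCCCC1=O | intermediate
6 | ethyl (1R)-1,3-dimethyl-2-oxocyclohexane-1-carboxylate (C3 epimers) | CCOC(=O)[C@]1(C)CCCC(C)C1=O | intermediate
7 | ethyl (1R)-1,3-dimethyl-2-{[(prop-2-en-1-yloxy)carbonyl]oxy}cyclohex-2-ene-1-carboxylate | CCOC(=O)[C@]1(C)CCCC(C)=C1OC(=O)OCC=C | intermediate
8 | ethyl (1R,3S)-1,3-dimethyl-2-oxo-3-(prop-2-en-1-yl)cyclohexane-1-carboxylate | CCOC(=O)[C@]1(C)CCC[C@@](C)(CC=C)C1=O | intermediate
9 | ethyl (1R,3S)-1,3-dimethyl-2-oxo-3-(2-oxoethyl)cyclohexane-1-carboxylate (not isolated) | CCOC(=O)[C@]1(C)CCC[C@@](C)(CC=O)C1=O | intermediate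
10 | ethyl (1R,2S,3S)-2-hydroxy-3-(2-hydroxyethyl)-1,3-dimethylcyclohexane-1-carboxylate | CCOC(=O)[C@]1(C)CCC[C@@](C)(CCO)[C@@H]1O | intermediate
11 | ethyl (1R,2S,3S)-3-[2-(tert-butyldimethylsilyloxy)ethyl]-2-hydroxy-1,3-dimethylcyclohexane-1-carboxylate | CCOC(=O)[C@]1(C)CCC[C@@](C)(CCO[Si](C)(C)C(C)(C)C)[C@@H]1O | intermediate
12 | ethyl (1R,2S,3S)-3-[2-(tert-butyldimethylsilyloxy)ethyl]-1,3-dimethyl-2-(propanoyloxy)cyclohexane-1-carboxylate | CCOC(=O)[C@]1(C)CCC[C@@](C)(CCO[Si](C)(C)C(C)(C)C)[C@@H]1OC(=O)CC | intermediate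
13 | (4aR,8S,8aS)-8-[2-(tert-butyldimethylsilyloxy)ethyl]-4-hydroxy-3,4a,8-trimethyl-4a,5,6,7,8,8a-hexahydro-2H-chromen-2-one | CC1=C(O)[C@]2(C)CCC[C@@](C)(CCO[Si](C)(C)C(C)(C)C)[C@@H]2OC1=O | intermediate
14 | (4aR,8S,8aS)-8-[2-(tert-butyldimethylsilyloxy)ethyl]-3,4a,8-trimethyl-2-oxo-4a,5,6,7,8,8a-hexahydro-2H-chromen-4-yl trifluoromethanesulfonate | CC1=C(OS(=O)(=O)C(F)(F)F)[C@]2(C)CCC[C@@](C)(CCO[Si](C)(C)C(C)(C)C)[C@@H]2OC1=O | intermediate
15 | 2-(chloromethyl)-1,4-dimethoxybenzene | COc1ccc(OC)c(CCl)c1 | starting material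
16 | (2,5-dimethoxybenzyl)zinc chloride (not isolated) | COc1ccc(OC)c(C[Zn]Cl)c1 | intermediate
17 | (4aS,8S,8aS)-8-[2-(tert-butyldimethylsilyloxy)ethyl]-4-(2,5-dimethoxybenzyl)-3,4a,8-trimethyl-4a,5,6,7,8,8a-hexahydro-2H-chromen-2-one | CC1=C(Cc3cc(OC)ccc3OC)[C@]2(C)CCC[C@@](C)(CCO[Si](C)(C)C(C)(C)C)[C@@H]2OC1=O | intermediate
18 | (4aS,8S,8aS)-8-[2-(tert-butyldimethylsilyloxy)ethyl]-4-(2,5-dimethoxybenzyl)-3,4a,8-trimethyl-4a,5,6,7,8,8a-hexahydro-2H-chromen-2-ol (C2 epimers) | CC1=C(Cc3cc(OC)ccc3OC)[C@]2(C)CCC[C@@](C)(CCO[Si](C)(C)C(C)(C)C)[C@@H]2OC1O | intermediate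
19 | (2Z)-3-{(1S,2S,3S)-3-[2-(tert-butyldimethylsilyloxy)ethyl]-2-hydroxy-1,3-dimethylcyclohexyl}-4-(2,5-dimethoxyphenyl)-2-methylbut-2-enal (not isolated) | O=C/C(C)=C(/Cc1cc(OC)ccc1OC)[C@]1(C)CCC[C@@](C)(CCO[Si](C)(C)C(C)(C)C)[C@@H]1O | intermediate
20 | (1S,2S,6S)-6-[2-(tert-butyldimethylsilyloxy)ethyl]-2-[(2Z)-1-(2,5-dimethoxyphenyl)-3-methylpenta-2,4-dien-2-yl]-2,6-dimethylcyclohexan-1-ol | C=C/C(C)=C(/Cc1cc(OC)ccc1OC)[C@]1(C)CCC[C@@](C)(CCO[Si](C)(C)C(C)(C)C)[C@@H]1O | intermediate
21 | O-{(1S,2S,6S)-6-[2-(tert-butyldimethylsilyloxy)ethyl]-2-[(2Z)-1-(2,5-dimethoxyphenyl)-3-methylpenta-2,4-dien-2-yl]-2,6-dimethylcyclohexyl} S-methyl carbonodithioate | C=C/C(C)=C(/Cc1cc(OC)ccc1OC)[C@]1(C)CCC[C@@](C)(CCO[Si](C)(C)C(C)(C)C)[C@@H]1OC(=S)SC | intermediate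
22 | cis-fused (4S,5S,10R)-4-[2-(tert-butyldimethylsilyloxy)ethyl]-9-(2,5-dimethoxybenzyl)-4,8,10-trimethyl-Δ8(9)-octalin | CC1=C(Cc2cc(OC)ccc2OC)[C@]2(C)CCC[C@@](C)(CCO[Si](C)(C)C(C)(C)C)[C@@H]2CC1 | intermediate
23 | 2-[(4S,5S,10R)-9-(2,5-dimethoxybenzyl)-4,8,10-trimethyl-Δ8(9)-octalin-4-yl]ethan-1-ol | CC1=C(Cc2cc(OC)ccc2OC)[C@]2(C)CCC[C@@](C)(CCO)[C@@H]2CC1 | intermediate
24 | (4S,5S,10R)-9-(2,5-dimethoxybenzyl)-4-(2-iodoethyl)-4,8,10-trimethyl-Δ8(9)-octalin | CC1=C(Cc2cc(OC)ccc2OC)[C@]2(C)CCC[C@@](C)(CCI)[C@@H]2CC1 | intermediate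
25 | 2-methylcyclohexane-1,3-dione | CC1C(=O)CCCC1=O | starting material
26 | 2-methyl-2-(prop-2-en-1-yl)cyclohexane-1,3-dione | C=CCC1(C)C(=O)CCCC1=O | intermediate
27 | (2S,3S)-3-hydroxy-2-methyl-2-(prop-2-en-1-yl)cyclohexan-1-one | O=C1CCC[C@H](O)[C@]1(C)CC=C | intermediate
28 | 2-methylbut-3-en-2-ol | C=CC(C)(C)O | starting material
29 | (2S,3S)-3-hydroxy-2-[(2E)-4-hydroxy-4-methylpent-2-en-1-yl]-2-methylcyclohexan-1-one | O=C1CCC[C@H](O)[C@]1(C)C/C=C/C(C)(C)O | intermediate
30 | (2S,3S)-3-hydroxy-2-(4-hydroxy-4-methylpentyl)-2-methylcyclohexan-1-one | O=C1CCC[C@H](O)[C@]1(C)CCCC(C)(C)O | intermediate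
31 | (5aS,9aS)-2,2,5a-trimethyloctahydro-1-benzoxepin-6(2H)-one | O=C1CCC[C@@H]2OC(C)(C)CCC[C@@]21C | intermediate
32 | (5aS,7R,9aS)-2,2,5a,7-tetramethyloctahydro-1-benzoxepin-6(2H)-one | O=C1[C@H](C)CC[C@@H]2OC(C)(C)CCC[C@@]21C | intermediate
33 | 2-[9-(2,5-dimethoxybenzyl)-4,8,10-trimethyl-Δ8(9)-octalin-4-yl]ethyllithium, configuration as in 24 (not isolated) | CC1=C(Cc2cc(OC)ccc2OC)[C@]2(C)CCC[C@@](C)(CC[Li])[C@@H]2CC1 | intermediate
34 | (5aS,6R,7R,9aS)-6-{2-[(4S,5S,10R)-9-(2,5-dimethoxybenzyl)-4,8,10-trimethyl-Δ8(9)-octalin-4-yl]ethyl}-2,2,5a,7-tetramethyldecahydro-1-benzoxepin-6-ol | CC1=C(Cc2cc(OC)ccc2OC)[C@]2(C)CCC[C@@](C)(CC[C@@]3(O)[C@H](C)CC[C@@H]4OC(C)(C)CCC[C@@]43C)[C@@H]2CC1 | intermediate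
35 | quinone corresponding to 34 (2-substituted cyclohexa-2,5-diene-1,4-dione) | CC1=C(CC2=CC(=O)C=CC2=O)[C@]2(C)CCC[C@@](C)(CC[C@@]3(O)[C@H](C)CC[C@@H]4OC(C)(C)CCC[C@@]43C)[C@@H]2CC1 | intermediate
36 | hydroquinone corresponding to 34 (2-substituted benzene-1,4-diol) | CC1=C(Cc2cc(O)ccc2O)[C@]2(C)CCC[C@@](C)(CC[C@@]3(O)[C@H](C)CC[C@@H]4OC(C)(C)CCC[C@@]43C)[C@@H]2CC1 | intermediate
37 | CNP0125037.2, bis(hydrogen sulfate) of 36 | CC1=C(Cc2cc(OS(=O)(=O)O)ccc2OS(=O)(=O)O)[C@]2(C)CCC[C@@](C)(CC[C@@]3(O)[C@H](C)CC[C@@H]4OC(C)(C)CCC[C@@]43C)[C@@H]2CC1 | target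

**Step count**

Total steps: 27. Longest linear sequence: 21 (steps 1–17 and 24–27); the oxepane ketone branch is steps 18–23.

**Steps most likely to fail, with fallbacks**

Step 15. The hindered C5 radical may take hydrogen from the stannane before it cyclises, or C6 may bond on the wrong face and give the trans ring fusion. The fallback closes the same C5–C6 bond from the carbonyl and sets C5 afterwards by directed hydrogenation. It sets out from 20, which is oxidised (Dess–Martin periodinane) to the dienyl ketone F1. SmI2/HMPA/t-BuOH should cyclise its ketyl onto C6, with protonation of the allylsamarium at C7, to give the ring-fusion tertiary alcohol F2. Burgess dehydration can only go towards C6 and should give the 5(6),8(9)-diene silyl ether F3, which TBAF converts into the dienol F4. The hydroxyethyl arm of F4 lies on the face of the C10 methyl, so hydrogenation with Crabtree's catalyst should deliver hydrogen to C5 from that face and return to the route at 23.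

Step 23. The two Cb epimers of the cis-fused bicyclic ketone may differ too little in energy, so equilibration may not give a useful bias. The fallback sets Cb before the oxepane is closed, on a monocyclic ketone with a larger conformational bias. It sets out from 30, whose secondary hydroxyl is silylated (TBSCl, imidazole) to the silyl ether F5. Methylation (LDA, 2.2 equiv; MeI) and NaOMe equilibration should give the 6-methyl ketone F6, in which the axial silyloxy chair places the new methyl equatorial and cis to oxygen. HF·pyridine followed by catalytic TfOH then removes the silyl group and closes the oxepane, returning to the route at 32.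

Step 24. The basic alkyllithium may enolise the hindered ketone at Cb or add with incomplete facial selectivity. The fallback replaces the sp3 nucleophile by an acetylide. It sets out from 23, which is oxidised (Dess–Martin periodinane) to the aldehyde F7. Nonafluorobutanesulfonyl fluoride and a phosphazene base convert it, through the alkenyl nonaflate F8, into the terminal alkyne F9. Its cerium acetylide (n-BuLi; CeCl3) should add to 32 on the same equatorial trajectory to give the propargylic alcohol F10. Hydrogenation of the alkyne (H2, Pd/C, EtOAc/Et3N), which the tetrasubstituted alkene should survive, returns to the route at 34.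

**Further compounds**

F1 | step 15 | (2S,6S)-2-[2-(tert-butyldimethylsilyloxy)ethyl]-6-[(2Z)-1-(2,5-dimethoxyphenyl)-3-methylpenta-2,4-dien-2-yl]-2,6-dimethylcyclohexan-1-one | C=C/C(C)=C(/Cc1cc(OC)ccc1OC)[C@]1(C)CCC[C@@](C)(CCO[Si](C)(C)C(C)(C)C)C1=O
F2 | step 15 | 4-[2-(tert-butyldimethylsilyloxy)ethyl]-9-(2,5-dimethoxybenzyl)-4,8,10-trimethyl-Δ8(9)-octalin-5-ol (C5 configuration open) | CC1=C(Cc2cc(OC)ccc2OC)[C@]2(C)CCC[C@@](C)(CCO[Si](C)(C)C(C)(C)C)C2(O)CC1
F3 | step 15 | 4-[2-(tert-butyldimethylsilyloxy)ethyl]-9-(2,5-dimethoxybenzyl)-4,8,10-trimethyl-Δ5(6),Δ8(9)-hexalin | CC1=C(Cc2cc(OC)ccc2OC)[C@]2(C)CCC[C@@](C)(CCO[Si](C)(C)C(C)(C)C)C2=CC1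
F4 | step 15 | 2-[9-(2,5-dimethoxybenzyl)-4,8,10-trimethyl-Δ5(6),Δ8(9)-hexalin-4-yl]ethan-1-ol | CC1=C(Cc2cc(OC)ccc2OC)[C@]2(C)CCC[C@@](C)(CCO)C2=CC1
F5 | step 23 | (2S,3S)-3-(tert-butyldimethylsilyloxy)-2-(4-hydroxy-4-methylpentyl)-2-methylcyclohexan-1-one | O=C1CCC[C@H](O[Si](C)(C)C(C)(C)C)[C@]1(C)CCCC(C)(C)O
F6 | step 23 | (2S,3S,6R)-3-(tert-butyldimethylsilyloxy)-2-(4-hydroxy-4-methylpentyl)-2,6-dimethylcyclohexan-1-one | O=C1[C@H](C)CC[C@H](O[Si](C)(C)C(C)(C)C)[C@]1(C)CCCC(C)(C)O
F7 | step 24 | 2-[9-(2,5-dimethoxybenzyl)-4,8,10-trimethyl-Δ8(9)-octalin-4-yl]acetaldehyde (configuration as in 23) | CC1=C(Cc2cc(OC)ccc2OC)[C@]2(C)CCC[C@@](C)(CC=O)[C@@H]2CC1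
F8 | step 24 | 2-[9-(2,5-dimethoxybenzyl)-4,8,10-trimethyl-Δ8(9)-octalin-4-yl]ethenyl nonafluorobutane-1-sulfonate (not isolated) | CC1=C(Cc2cc(OC)ccc2OC)[C@]2(C)CCC[C@@](C)(C=COS(=O)(=O)C(F)(F)C(F)(F)C(F)(F)C(F)(F)F)[C@@H]2CC1
F9 | step 24 | 9-(2,5-dimethoxybenzyl)-4-ethynyl-4,8,10-trimethyl-Δ8(9)-octalin (configuration as in 23) | CC1=C(Cc2cc(OC)ccc2OC)[C@]2(C)CCC[C@@](C)(C#C)[C@@H]2CC1
F10 | step 24 | (5aS,6R,7R,9aS)-6-{[9-(2,5-dimethoxybenzyl)-4,8,10-trimethyl-Δ8(9)-octalin-4-yl]ethynyl}-2,2,5a,7-tetramethyldecahydro-1-benzoxepin-6-ol | CC1=C(Cc2cc(OC)ccc2OC)[C@]2(C)CCC[C@@](C)(C#C[C@@]3(O)[C@H](C)CC[C@@H]4OC(C)(C)CCC[C@@]43C)[C@@H]2CC1
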